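(The numbers in the tables stem from a simulated flask with constants of no real substance, noise included.)

Molar is the unit of the number I carry through these flasks.

| flask | substrate | partner | capture agent | remark | time |
|---|---|---|---|---|---|
| gamma | 0.017 M | 1.5 equiv | 0.50 mM | run made earlier |  |
| Wednesday's | 0.025 M | 1.50 equiv | 0.500 mM |  | 5.0 min |
| Thursday's | 0.025 M | 1.50 equiv | 0.650 mM |  | 5.0 min |

gamma run (percent of the substrate charged)

| time / s | target / % | side product / % | trapped intermediate / % | substrate / % | open intermediate / % |
|---|---|---|---|---|---|
| 15.0 | 5.1 | 1.9 | 0 | 75.8 | 16.7 |
| 30.0 | 13.0 | 4.5 | 0.4 | 56.4 | 24.1 |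
| 50.0 | 20.8 | 8.3 | 0 | 37.7 | 28.7 |
| 60.0 | 24.9 | 9.6 | 0.1 | 31.2 | 29.1 |
| 80.0 | 29.1 | 11.6 | 0.2 | 21.0 | 29.5 |
| 90.0 | 31.6 | 13.0 | 0.7 | 16.9 | 28.9 |
| 120 | 35.6 | 14.3 | 1.1 | 9.0 | 27.0 |

(standard deviation of a reading: 0.3 percentage points)

- a species is counted by the substrate in it: one side product counts as two
- the earlier runs were read with a standard deviation of 0.3 percentage points

- which of these there is most of at the end, counted by the substrate in it, Wednesday's (side product / trapped intermediate / target / open intermediate)
- which of these there is most of at the end, counted by the substrate in it, Thursday's (side product / trapped intermediate / target / open intermediate)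
- amount of the one of these that there is most of at the end, in percent of the substrate charged, Wednesday's
- amount of the one of these that there is most of at the end, in percent of the substrate charged, Thursday's

First question: how does the gamma run split? At its last reading, target over side product is S = 2.49.

Second question: does that split survive a new charge? I define the pull as target gained per second per open intermediate. It is 0.0186 s⁻¹ early and 0.00617 s⁻¹ late, a fall by a factor of 3.01. Yet target then holds 35.6% of the substrate against 1.5 equiv of partner charged. So I assume partner is lost mainly to itself, in its square. On that assumption its summed pull changes little with the charge, while side product, which I take to need substrate, gains with the charge. I therefore take S to go as one over the charge, with S times the charge fixed at these equivalents. That product is the crossing concentration K, by this reading of the gamma run the substrate charge at which target and side product end level: K = 0.0423 M.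

Both new flasks lie lower, 0.025 M, so I expect target to lead, with S = 1.69. Over the last gamma stretch these two gained 67.1% of what the substrate lost, so I expect 55.9% together and target near 35.2%. Thursday's capture agent can hold 2.60% of the substrate, far below that, so I reckon Thursday's the same.

The forecast also names target, but higher: 46% Wednesday's and 45% Thursday's, holding that “Target and side product stay in a fixed ratio”.

The flasks give target on both days, 39.6% Wednesday's and 39.6% Thursday's.

    substrate → open intermediate (k = 0.0180 s⁻¹)
    partner + open intermediate → target (k = 2.00 M⁻¹ s⁻¹)
    2 partner → homo product (k = 0.860 M⁻¹ s⁻¹)
    open intermediate + capture agent → trapped intermediate (k = 0.640 M⁻¹ s⁻¹)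
    substrate + open intermediate → side product (k = 0.420 M⁻¹ s⁻¹)
    open intermediate → decomposed reagent (k = 0.00450 s⁻¹)

Wednesday's ends with 20.3% side product, so its own K is 0.0488 M, above my reading. The neighbouring flask is Thursday's with 0.062 M of substrate, above K, so the same reckoning gives that neighbouring flask S = 0.682, with target behind. That neighbouring flask ends with 29.9% target against 36.0% side product, S = 0.831, and with the recipe's equivalents and loadings the two stand level at 0.0510 M of substrate.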